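A direct plan would build the benzene ring first and attach the side-chain ketone last: the vinylketene made from (2E)-3-methoxy-7-methylocta-2,6-dienoic acid A1 would add to the silyl ynol ether triisopropyl[(3-methoxy-5-methylhex-4-en-1-yn-1-yl)oxy]silane A2; heating would carry the cyclobutenone through ring opening, 6π closure, loss of methanol to an o-quinone methide and oxa-6π closure to 7-methoxy-2,2-dimethyl-8-(3-methylbut-2-en-1-yl)-2H-chromen-5-ol A3; A3 would then be acylated at C6 with 4-hydroxyphenylacetic acid A4 and trifluoroacetic anhydride.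
Its weakest steps would be:
(a) the thermal cascade from A1 and A2 to A3: at least six consecutive events in one flask, one of them the ionisation of a benzylic methyl ether (a poor leaving group) to the quinone methide, with ketene dimerisation and the wrong [2+2] regiochemistry as open exits;
(b) the making of A2: oxidation of a lithium acetylide to an ynolate and O-silylation, capricious low-temperature chemistry spent on a partner that brings only three ring atoms and a stereocentre made to be destroyed;
(c) the final Friedel–Crafts acylation of A3 with A4: the most hindered C–C bond (at C6, between two oxygen-bearing carbons) is formed last, in acid, on a chromene and a prenyl group that cyclise or add acid easily, with two free phenols competing for the acylating agent.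

**Retrosynthetic overview**
The hexasubstituted benzene ring of the chromene (C4a, C5, C6, C7, C8, C8a; oxygen on C5, C7, C8a and carbon on C4a, C6, C8, a masked acylphloroglucinol) would be closed last, by cutting C7–C8 and C5–C6.
The key step would join two fragments of similar size, the silyl dienolate of a 2H-pyran-5-carboxylate (C5, C4a, C8a, C8 with its prenyl group, and the finished pyran ring) and an acylketene dimethyl acetal (C7, C6 and the complete arylacetyl ketone), by vinylogous Mukaiyama–Michael addition and Claisen (Dieckmann) condensation, much as a tetraketide with masked carbonyl groups is folded in biosynthesis.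
Ring order: pyran first (Knoevenagel/oxa-6π on a prenylated keto ester), benzene second; the key step gives the target itself.
The ester carbonyl becomes the free 5-OH and the surviving acetal methoxy the 7-OMe, the ketone is present from the start and the prenyl group from the first step, so the design has no ketene/quinone methide cascade, no ynolate and no late acylation of the acid-sensitive chromene.
Key step: step 6

Remark: the target has no stereocentre and no configured acyclic double bond; the transient stereocentres in the intermediates of the last step are racemic and are erased by enolisation.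

**Route**

Step 1
Reactants: 1 methyl acetoacetate; 2 1-bromo-3-methylbut-2-ene (prenyl bromide)
Product: 4 methyl 7-methyl-3-oxooct-6-enoate, via acetoacetate dianion 3 (not isolated)
Conditions: NaH (1.1 equiv), THF, 0 °C; n-BuLi (1.05 equiv), 0 °C; 2, 0 °C → rt; aq HCl
Reagents that add atoms: none
Why: Huckin–Weiler alkylation, in which the terminal carbanion of the acetoacetate dianion is the more nucleophilic site and displaces the primary allylic bromide (SN2), so the prenyl group sits on the carbon that becomes C8; no stereocentre is formed.

Step 2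
Reactants: 4 methyl 7-methyl-3-oxooct-6-enoate; 5 3-methylbut-2-enal (prenal)
Product: 7 methyl 2,2-dimethyl-6-(4-methylpent-3-en-1-yl)-2H-pyran-5-carboxylate, via 1-oxatriene 6 (not isolated)
Conditions: ethylenediammonium diacetate (10 mol %), MeOH, rt → 40 °C
Reagents that add atoms: none
Why: Knoevenagel condensation at the active methylene followed by oxa-6π electrocyclisation of 1-oxatriene 6 through the ketone oxygen (formal [3+3] annulation of a 1,3-dicarbonyl compound with an enal), the gem-dimethyl terminus and the conjugated ester holding the valence equilibrium on the 2H-pyran side; the closure forms O1–C2 of the chromene, leaves C4a without hydrogen and creates no stereocentre.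

Step 3
Reactants: 7 methyl 2,2-dimethyl-6-(4-methylpent-3-en-1-yl)-2H-pyran-5-carboxylate
Product: 9 {[(2,2-dimethyl-6-(4-methylpent-3-en-1-ylidene)-2H-pyran-5(6H)-ylidene)(methoxy)methyl]oxy}trimethylsilane, via lithium dienolate 8 (not isolated)
Conditions: LiN(i-Pr)2 (1.1 equiv), THF, −78 °C; Me3SiCl (1.3 equiv), −78 → 0 °C; pentane, filtration, evaporation; used crude
Reagents that add atoms: chlorotrimethylsilane, C[Si](C)(C)Cl
Why: Kinetic γ-deprotonation of the vinylogous carbonate (the α-carbon C4a bears no hydrogen) and O-silylation of the lithium dienolate should give a cyclic Chan–Brassard-type silyl ketene acetal that is nucleophilic at the future C8; no stereocentre is formed.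

Step 4
Reactants: 10 4-hydroxyphenylacetic acid
Product: 11 [4-(acetyloxy)phenyl]acetic acid
Conditions: Ac2O (1.2 equiv), aq NaOH (2.2 equiv), 0 °C; aq HCl to pH 2
Reagents that add atoms: acetic anhydride, CC(=O)OC(C)=O
Why: Chemoselective O-acetylation of the phenoxide in aqueous base (Schotten–Baumann conditions; any mixed anhydride of the carboxylate hydrolyses back) installs a phenol mask that the methoxide of the last step removes in the same flask.

Step 5
Reactants: 11 [4-(acetyloxy)phenyl]acetic acid; 12 1,1-dimethoxyethene
Product: 14 4-(4,4-dimethoxy-2-oxobut-3-en-1-yl)phenyl acetate, via acid chloride 13 (not isolated)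
Conditions: (COCl)2 (1.2 equiv), cat. DMF, CH2Cl2, 0 °C → rt, evaporate; 12 (2.5 equiv), Et2O, 0 °C → rt; evaporate, short filtration through basic alumina
Reagents that add atoms: none
Why: Acid chloride formation and C-acylation of the ketene acetal (McElvain acylation), with a second equivalent of 12 taking up hydrogen chloride as methyl acetate and chloromethane, should give a β,β-dimethoxy enone whose C7 is electrophilic, at the carboxyl oxidation level, and already carries the future 7-OMe; no stereocentre is formed.

Step 6
Reactants: 9 {[(2,2-dimethyl-6-(4-methylpent-3-en-1-ylidene)-2H-pyran-5(6H)-ylidene)(methoxy)methyl]oxy}trimethylsilane; 14 4-(4,4-dimethoxy-2-oxobut-3-en-1-yl)phenyl acetate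
Product: 18 1-[5-hydroxy-7-methoxy-2,2-dimethyl-8-(3-methylbut-2-en-1-yl)-2H-chromen-6-yl]-2-(4-hydroxyphenyl)ethan-1-one (target), via Mukaiyama adduct 15 (not isolated), via vinylogous ester 16 (not isolated), via dienone tautomer 17 (not isolated)
Conditions: 9 (1.3 equiv), Me3SiOTf (0.2 equiv), CH2Cl2, −78 → −30 °C; then NaOMe (6 equiv), MeOH, −30 → 50 °C, argon; AcOH
Reagents that add atoms: none
Why: Proposed new method: Me3SiOTf would silylate the carbonyl of 14 to a 1,1-dimethoxy-3-silyloxyallyl cation that the γ-carbon (C8) of silyl dienolate 9 attacks at the acetal carbon C7 (vinylogous Mukaiyama–Michael addition) to give 15; methoxide would then desilylate 15, expel one methoxide (E1cB) and cleave the aryl acetate to give vinylogous ester 16, whose C8–H lies between two vinylogous carbonyl systems, and the resulting dienolate would attack the pyran ester through its α-carbon C6 (intramolecular Claisen/Dieckmann condensation) to give 17, which enolises to the chelated phenol. The closest known reactions are the Staunton–Weinreb Michael/Dieckmann annulation of toluate anions, the silyl triflate-promoted conjugate addition of silyl ketene acetals to 4-pyranones and β-alkoxy enones, and the base-induced Claisen folding of 3,5,7-triketo esters to acylphloroglucinols. The only ring closed is the benzene ring (bonds C7–C8 and C5–C6, the second by a 6-exo-trig closure onto the ester carbon), on a pyran that is already in place. No stereocentre survives, since the centre at C8 in 15 and 16 and that at C6 in 17 are erased by enolisation. The step needs γ- over α-attack of the dienolate (the α-carbon C4a is fully substituted), a single addition at C7 (a second one would have to build a quaternary carbon next to the branched C8), and Claisen instead of aldol closure (C4a carries no hydrogen, so only C6 can reach an acyl carbon through a six-membered transition state). The ester carbonyl becomes the free 5-OH and the surviving acetal methoxy the 7-OMe, so the two oxygens ortho to the ketone are told apart by construction.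

**Compound list**
1 | methyl acetoacetate (methyl 3-oxobutanoate) | COC(=O)CC(C)=O | starting material
2 | 1-bromo-3-methylbut-2-ene (prenyl bromide) | CC(C)=CCBr | starting material
3 | sodium lithium dianion of methyl acetoacetate (not isolated) | [Na+].[Li+].[CH2-]C(=O)[CH-]C(=O)OC | intermediate
4 | methyl 7-methyl-3-oxooct-6-enoate | COC(=O)CC(=O)CCC=C(C)C | intermediate
5 | 3-methylbut-2-enal (prenal) | CC(C)=CC=O | starting material
6 | methyl (2E)-5-methyl-2-(5-methylhex-4-enoyl)hexa-2,4-dienoate (1-oxatriene, not isolated; the 2E isomer is the one that cyclises) | COC(=O)/C(=C/C=C(C)C)C(=O)CCC=C(C)C | intermediate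
7 | methyl 2,2-dimethyl-6-(4-methylpent-3-en-1-yl)-2H-pyran-5-carboxylate | COC(=O)C1=C(CCC=C(C)C)OC(C)(C)C=C1 | intermediate
8 | lithium (2,2-dimethyl-6-(4-methylpent-3-en-1-ylidene)-2H-pyran-5(6H)-ylidene)(methoxy)methanolate (lithium dienolate of 7, mixture of geometric isomers, not isolated) | [Li+].COC([O-])=C1C=CC(C)(C)OC1=CCC=C(C)C | intermediate
9 | {[(2,2-dimethyl-6-(4-methylpent-3-en-1-ylidene)-2H-pyran-5(6H)-ylidene)(methoxy)methyl]oxy}trimethylsilane (silyl ketene acetal, mixture of geometric isomers) | COC(O[Si](C)(C)C)=C1C=CC(C)(C)OC1=CCC=C(C)C | intermediate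
10 | 4-hydroxyphenylacetic acid | OC(=O)Cc1ccc(O)cc1 | starting material
11 | [4-(acetyloxy)phenyl]acetic acid | CC(=O)Oc1ccc(CC(O)=O)cc1 | intermediate
12 | 1,1-dimethoxyethene (ketene dimethyl acetal) | COC(=C)OC | starting material
13 | [4-(acetyloxy)phenyl]acetyl chloride (not isolated) | CC(=O)Oc1ccc(CC(Cl)=O)cc1 | intermediate
14 | 4-(4,4-dimethoxy-2-oxobut-3-en-1-yl)phenyl acetate | CC(=O)Oc1ccc(CC(=O)C=C(OC)OC)cc1 | intermediate
15 | methyl 6-{9-[4-(acetyloxy)phenyl]-6,6-dimethoxy-2-methyl-8-[(trimethylsilyl)oxy]nona-2,7-dien-5-yl}-2,2-dimethyl-2H-pyran-5-carboxylate (racemic, enol ether geometry not defined, not isolated) | COC(=O)C1=C(C(CC=C(C)C)C(OC)(OC)C=C(O[Si](C)(C)C)Cc2ccc(OC(C)=O)cc2)OC(C)(C)C=C1 | intermediate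
16 | methyl 6-[9-(4-hydroxyphenyl)-6-methoxy-2-methyl-8-oxonona-2,6-dien-5-yl]-2,2-dimethyl-2H-pyran-5-carboxylate (racemic, E/Z mixture at the enol ether, not isolated) | COC(=O)C1=C(C(CC=C(C)C)C(OC)=CC(=O)Cc2ccc(O)cc2)OC(C)(C)C=C1 | intermediate
17 | 6-[(4-hydroxyphenyl)acetyl]-7-methoxy-2,2-dimethyl-8-(3-methylbut-2-en-1-yl)-2H-chromen-5(6H)-one (racemic keto tautomer, not isolated) | O=C1C(C(=O)Cc2ccc(O)cc2)C(OC)=C(CC=C(C)C)C2=C1C=CC(C)(C)O2 | intermediate
18 | 1-[5-hydroxy-7-methoxy-2,2-dimethyl-8-(3-methylbut-2-en-1-yl)-2H-chromen-6-yl]-2-(4-hydroxyphenyl)ethan-1-one | COc1c(CC=C(C)C)c2c(c(O)c1C(=O)Cc1ccc(O)cc1)C=CC(C)(C)O2 | target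

**Step count and risks**
Total steps: 6. Longest linear sequence: 4 (steps 1, 2, 3, 6); steps 4 and 5 make the second fragment.

Steps most likely to fail, each with a fallback:

1. The benzannulation (step 6, the labelled step). The silylated ketene acetal may lose a benzylic proton (silyl transfer to a 2-silyloxydiene) faster than the hindered C8 nucleophile adds, or the dienolate may be reprotonated before the Claisen closure. The fallback would keep the pyran-first order, close the ring by known enolate chemistry on an ester, and bring in the benzyl ketone afterwards. It would set out from 9. Acylation of the silyl dienolate at its γ-carbon with methyl malonyl chloride (cat. Me3SiOTf, CH2Cl2, −78 → 20 °C, the known γ-acylation of silyl dienolates by acid chlorides) would give the β-keto ester methyl 6-(1-methoxy-7-methyl-1,3-dioxooct-6-en-4-yl)-2,2-dimethyl-2H-pyran-5-carboxylate F1. O-methylation of its enolate (Me2SO4, K2CO3, DMF) would give the β-methoxy enoate methyl 6-[(2E)-1,3-dimethoxy-7-methyl-1-oxoocta-2,6-dien-4-yl]-2,2-dimethyl-2H-pyran-5-carboxylate F2. NaOMe in MeOH would close the benzene ring by Claisen condensation to the salicylate methyl 5-hydroxy-7-methoxy-2,2-dimethyl-8-(3-methylbut-2-en-1-yl)-2H-chromene-6-carboxylate F3. Addition of {4-[(tert-butyldimethylsilyl)oxy]benzyl}magnesium chloride F4 (from the benzylic chloride and Mg, in excess; the hindered, chelated ester should stop at the ketone, which is held as its enolate) would give the silyl ether 2-{4-[(tert-butyldimethylsilyl)oxy]phenyl}-1-[5-hydroxy-7-methoxy-2,2-dimethyl-8-(3-methylbut-2-en-1-yl)-2H-chromen-6-yl]ethan-1-one F5. Bu4NF would then return to the route at 18.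

2. The acylation of the ketene acetal (step 5). Chloride may demethylate the dimethoxycarbenium intermediate to the β-keto ester, the acid chloride may be dehydrochlorinated to an arylketene, or 14 may hydrolyse on isolation. The fallback would make the same functional group from an alkoxyalkyne instead of a ketene acetal. It would set out from 10. Coupling with MeNHOMe·HCl (EDC·HCl, Et3N) would give 2-(4-hydroxyphenyl)-N-methoxy-N-methylacetamide F6. Silylation (t-BuMe2SiCl, imidazole) would give 2-{4-[(tert-butyldimethylsilyl)oxy]phenyl}-N-methoxy-N-methylacetamide F7. Addition of lithium methoxyacetylide (from chloroacetaldehyde dimethyl acetal and LiNEt2) would give the ynone 1-{4-[(tert-butyldimethylsilyl)oxy]phenyl}-4-methoxybut-3-yn-2-one F8. Base-catalysed addition of methanol (cat. Et3N, MeOH, 0 °C) would give the ketene acetal 1-{4-[(tert-butyldimethylsilyl)oxy]phenyl}-4,4-dimethoxybut-3-en-2-one F9, which would take the place of 14 in step 6. The methoxide of that step also cleaves the aryl silyl ether, so the fallback comes back to the route at 18.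

3. The pyran annulation (step 2). Conjugate addition of the keto ester to the enal or self-condensation of 5 under amine catalysis may compete, or the 1-oxatriene/2H-pyran equilibrium may lie unfavourably for the keto ester with the long side chain. The fallback would change the order of bond formation. It would set out from 1 and 5, condensed under the same catalysis to the parent pyran methyl 2,2,6-trimethyl-2H-pyran-5-carboxylate F10, the simplest case of this annulation. Its lithium dienolate (LiN(i-Pr)2, THF, −78 °C) would then be alkylated at the γ-carbon (the 6-methyl group) with 2, coming back to the route at 7 with step 1 omitted.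

**Further compounds**
F1 | step 6 | methyl 6-(1-methoxy-7-methyl-1,3-dioxooct-6-en-4-yl)-2,2-dimethyl-2H-pyran-5-carboxylate (racemic) | COC(=O)CC(=O)C(CC=C(C)C)C1=C(C(=O)OC)C=CC(C)(C)O1
F2 | step 6 | methyl 6-[(2E)-1,3-dimethoxy-7-methyl-1-oxoocta-2,6-dien-4-yl]-2,2-dimethyl-2H-pyran-5-carboxylate (racemic) | COC(=O)/C=C(/OC)C(CC=C(C)C)C1=C(C(=O)OC)C=CC(C)(C)O1
F3 | step 6 | methyl 5-hydroxy-7-methoxy-2,2-dimethyl-8-(3-methylbut-2-en-1-yl)-2H-chromene-6-carboxylate | COC(=O)c1c(O)c2C=CC(C)(C)Oc2c(CC=C(C)C)c1OC
F4 | step 6 | {4-[(tert-butyldimethylsilyl)oxy]benzyl}magnesium chloride | CC(C)(C)[Si](C)(C)Oc1ccc(C[Mg]Cl)cc1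
F5 | step 6 | 2-{4-[(tert-butyldimethylsilyl)oxy]phenyl}-1-[5-hydroxy-7-methoxy-2,2-dimethyl-8-(3-methylbut-2-en-1-yl)-2H-chromen-6-yl]ethan-1-one | COc1c(CC=C(C)C)c2c(c(O)c1C(=O)Cc1ccc(O[Si](C)(C)C(C)(C)C)cc1)C=CC(C)(C)O2
F6 | step 5 | 2-(4-hydroxyphenyl)-N-methoxy-N-methylacetamide | CON(C)C(=O)Cc1ccc(O)cc1
F7 | step 5 | 2-{4-[(tert-butyldimethylsilyl)oxy]phenyl}-N-methoxy-N-methylacetamide | CON(C)C(=O)Cc1ccc(O[Si](C)(C)C(C)(C)C)cc1
F8 | step 5 | 1-{4-[(tert-butyldimethylsilyl)oxy]phenyl}-4-methoxybut-3-yn-2-one | COC#CC(=O)Cc1ccc(O[Si](C)(C)C(C)(C)C)cc1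
F9 | step 5 | 1-{4-[(tert-butyldimethylsilyl)oxy]phenyl}-4,4-dimethoxybut-3-en-2-one | COC(OC)=CC(=O)Cc1ccc(O[Si](C)(C)C(C)(C)C)cc1
F10 | step 2 | methyl 2,2,6-trimethyl-2H-pyran-5-carboxylate | COC(=O)C1=C(C)OC(C)(C)C=C1
A1 | direct plan | (2E)-3-methoxy-7-methylocta-2,6-dienoic acid | OC(=O)/C=C(\CCC=C(C)C)OC
A2 | direct plan | triisopropyl[(3-methoxy-5-methylhex-4-en-1-yn-1-yl)oxy]silane (racemic) | CC(C)[Si](OC#CC(OC)C=C(C)C)(C(C)C)C(C)C
A3 | direct plan | 7-methoxy-2,2-dimethyl-8-(3-methylbut-2-en-1-yl)-2H-chromen-5-ol | COc1cc(O)c2C=CC(C)(C)Oc2c1CC=C(C)C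
A4 | direct plan | 4-hydroxyphenylacetic acid | OC(=O)Cc1ccc(O)cc1
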